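The filicinic ring, the six-membered enolised triketone that carries C(CH3)2, the acetyl group and the bridging CH2, is read as a 3,5-dialkoxy-6,6-dimethylcyclohexa-2,4-dienone, the closed form of a dienylketene ending in C(CH3)2. It is therefore grown from a four-membered ring. 3-Ethoxy-4,4-dimethylcyclobutenone already holds C=O, CH, C-O and the quaternary carbon, and methoxyacetylene inserts the missing CH=C(O) pair in one thermal cascade. The step exploits the alternating ring oxygens, set by ynol ether polarity, and the gem-dimethyl carbon, which blocks aromatisation. Hydrolysis, C-acetylation and a Mannich/o-quinone methide union with aspidinol at the bridging CH2 complete the target.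

Key step: step 3

Remark: the enolised triketone rings are written in the tautomer of the target SMILES. All keto-enol tautomers interconvert freely, and the target has no stereocentre.

Step 1
Reactants: 1 isobutyryl chloride; 2 ethoxyacetylene
Product: 4 3-ethoxy-4,4-dimethylcyclobut-2-en-1-one, via dimethylketene 3 (not isolated)
Conditions: Et3N (1.3 equiv), Et2O, reflux
Reagents that add atoms: none
Why: Dehydrochlorination of 1 gives dimethylketene, and in the ketene/ynol ether [2+2] cycloaddition the nucleophilic CH terminus of 2 bonds to the ketene carbonyl carbon, so OEt ends up next to the quaternary carbon.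

Step 2
Reactants: 5 chloroacetaldehyde dimethyl acetal
Product: 7 methoxyacetylene, via sodium methoxyacetylide 6 (not isolated)
Conditions: NaNH2 (3.3 equiv), liq. NH3, -33 °C; NH3 off; cold brine; distil into a cold trap, keep as toluene solution
Reagents that add atoms: none
Why: Two successive base-induced β-eliminations (methanol, then hydrogen chloride) are the standard alkoxyacetylene synthesis from α-chloro acetals, and the methyl ether is chosen because, unlike 2, it has no β-hydrogen and cannot lose ketene by a retro-ene reaction at the temperature of step 3.

Step 3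
Reactants: 4 3-ethoxy-4,4-dimethylcyclobut-2-en-1-one; 7 methoxyacetylene
Product: 11 5-ethoxy-3-methoxy-6,6-dimethylcyclohexa-2,4-dien-1-one, via vinylketene 8 (not isolated), via 4-alkenylcyclobutenone 9 (not isolated), via dienylketene 10 (not isolated)
Conditions: 7 (3 equiv), toluene (0.5 M), BHT (trace), sealed tube, 155 °C
Reagents that add atoms: none
Why: Heating opens the C1-C4 bond of 4 by conrotatory 4π electrocyclic opening to vinylketene 8, the nucleophilic CH terminus of 7 attacks the ketene carbonyl carbon so that a [2+2] cycloaddition closes the transient four-membered ring of 9, and a second, reversible 4π opening gives dienylketene 10, whose isomer with the alkenyl group turned inward closes the six-membered ring by disrotatory 6π electrocyclisation at the C(=O)-C(CH3)2 bond. The closest known reaction type is the Danheiser cyclobutenone/ynol ether annulation, and its last event is the thermal reverse of the photochemical opening of 6,6-disubstituted cyclohexa-2,4-dienones. In sum the two alkyne carbons are inserted between C1 and C2 of the cyclobutenone, so all four atoms of the small ring end up in the six-membered ring (two-carbon ring expansion). No stereocentre remains in 11, because the one in racemic 9 is destroyed on opening. The step needs regioselectivity, secured by the polarity of the ynol ether (OMe lands meta to OEt and gives the 1,3,5-oxygen pattern), and it needs capture of 8 to outrun its 1,5-hydrogen shift, which the excess of 7 at high concentration favours. Tautomerisation to a phenol is impossible because the ring-closing terminus is C(CH3)2, so the product stays at the dienone level that filicinic acid requires.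

Step 4
Reactants: 11 5-ethoxy-3-methoxy-6,6-dimethylcyclohexa-2,4-dien-1-one
Product: 12 filicinic acid (3,5-dihydroxy-4,4-dimethylcyclohexa-2,5-dien-1-one)
Conditions: 2 M aq. HCl, THF, reflux
Reagents that add atoms: water O
Why: Both alkoxy groups are vinylogous ester oxygens, so acid-catalysed addition-elimination of water (vinylogous ester hydrolysis) should free the enolised triketone, which has no other acid-labile group.

Step 5
Reactants: 12 filicinic acid
Product: 14 acetylfilicinic acid (2-acetyl-3,5-dihydroxy-4,4-dimethylcyclohexa-2,5-dien-1-one), via enol acetate 13 (not isolated)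
Conditions: AcOH (1.05 equiv), DCC (1.1 equiv), DMAP (0.2 equiv), CH2Cl2/DMF, 0 °C to rt
Reagents that add atoms: acetic acid CC(=O)O
Why: Steglich-type O-acylation followed by DMAP-catalysed O-to-C acyl migration is the way 2-acyl cyclic 1,3-diones are made; the two ring CH positions of 12 are equivalent by symmetry, and the more acidic, less nucleophilic product should resist a second acylation.

Step 6
Reactants: 15 2-methylphloroglucinol (2-methylbenzene-1,3,5-triol); 16 butyryl chloride
Product: 17 1-(2,4,6-trihydroxy-3-methylphenyl)butan-1-one
Conditions: AlCl3 (4 equiv), CH2Cl2/PhNO2, 0 to 45 °C; aq. HCl work-up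
Reagents that add atoms: none
Why: Friedel-Crafts acylation of a very electron-rich arene whose two free positions are equivalent, with the first acyl group deactivating the ring towards a second one.

Step 7
Reactants: 17 1-(2,4,6-trihydroxy-3-methylphenyl)butan-1-one
Product: 18 aspidinol (1-(2,6-dihydroxy-4-methoxy-3-methylphenyl)butan-1-one)
Conditions: Me2SO4 (1.0 equiv), K2CO3 (1.0 equiv), acetone, rt
Reagents that add atoms: dimethyl sulfate COS(=O)(=O)OC
Why: Williamson-type O-methylation with one equivalent of weak base should select the 4-OH, which is the most acidic hydroxyl (para to the acyl group) and the only one that cannot be held in a hydrogen-bonded chelate with the ketone.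

Step 8
Reactants: 18 aspidinol
Product: 19 1-{3-[(dimethylamino)methyl]-2,6-dihydroxy-4-methoxy-5-methylphenyl}butan-1-one
Conditions: 37% aq. CH2O (1.1 equiv), 40% aq. Me2NH (1.1 equiv), EtOH, rt
Reagents that add atoms: formaldehyde C=O; dimethylamine CNC
Why: The phenolic Mannich reaction can occur only at the single unsubstituted ring carbon, which is activated by the ortho OH and ortho OMe and reacts far faster than the ketone α-CH2 under these mild conditions.

Step 9
Reactants: 19 the Mannich base of aspidinol; 14 acetylfilicinic acid
Product: 21 2-acetyl-6-[(3-butanoyl-2,4-dihydroxy-6-methoxy-5-methylphenyl)methyl]-3,5-dihydroxy-4,4-dimethylcyclohexa-2,5-dien-1-one (target), via o-quinone methide 20 (not isolated)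
Conditions: 14 (1.1 equiv), 1,4-dioxane, 90 °C, N2 sweep
Reagents that add atoms: none
Why: Proton transfer from the acidic triketone 14 to the amine triggers retro-Mannich loss of Me2NH to the o-quinone methide, and the only CH carbon of the enolate of 14 adds in a Michael addition driven by rearomatisation, so only the mixed methylene-bridged product can form directly.

Compound list
1 | isobutyryl chloride | CC(C)C(=O)Cl | starting material
2 | ethoxyacetylene | CCOC#C | starting material
3 | dimethylketene | CC(C)=C=O | intermediate
4 | 3-ethoxy-4,4-dimethylcyclobut-2-en-1-one | CCOC1=CC(=O)C1(C)C | intermediate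
5 | chloroacetaldehyde dimethyl acetal (2-chloro-1,1-dimethoxyethane) | COC(CCl)OC | starting material
6 | sodium methoxyacetylide | [Na+].[C-]#COC | intermediate
7 | methoxyacetylene | COC#C | intermediate
8 | vinylketene, 3-ethoxy-4-methylpenta-1,3-dien-1-one | CCOC(C=C=O)=C(C)C | intermediate
9 | 4-(1-ethoxy-2-methylprop-1-en-1-yl)-3-methoxycyclobut-2-en-1-one (racemic) | COC1=CC(=O)C1C(OCC)=C(C)C | intermediate
10 | dienylketene, (3E)-5-ethoxy-3-methoxy-6-methylhepta-1,3,5-trien-1-one | O=C=C/C(OC)=C\C(OCC)=C(C)C | intermediate
11 | 5-ethoxy-3-methoxy-6,6-dimethylcyclohexa-2,4-dien-1-one | CCOC1=CC(OC)=CC(=O)C1(C)C | intermediate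
12 | filicinic acid, 3,5-dihydroxy-4,4-dimethylcyclohexa-2,5-dien-1-one | CC1(C)C(O)=CC(=O)C=C1O | intermediate
13 | 5-hydroxy-4,4-dimethyl-3-oxocyclohexa-1,5-dien-1-yl acetate | CC(=O)OC1=CC(=O)C(C)(C)C(O)=C1 | intermediate
14 | acetylfilicinic acid, 2-acetyl-3,5-dihydroxy-4,4-dimethylcyclohexa-2,5-dien-1-one | CC(=O)C1=C(O)C(C)(C)C(O)=CC1=O | intermediate
15 | 2-methylphloroglucinol | Cc1c(O)cc(O)cc1O | starting material
16 | butyryl chloride | CCCC(=O)Cl | starting material
17 | 1-(2,4,6-trihydroxy-3-methylphenyl)butan-1-one | CCCC(=O)c1c(O)cc(O)c(C)c1O | intermediate
18 | aspidinol, 1-(2,6-dihydroxy-4-methoxy-3-methylphenyl)butan-1-one | CCCC(=O)c1c(O)cc(OC)c(C)c1O | intermediate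
19 | 1-{3-[(dimethylamino)methyl]-2,6-dihydroxy-4-methoxy-5-methylphenyl}butan-1-one | CCCC(=O)c1c(O)c(C)c(OC)c(CN(C)C)c1O | intermediate
20 | o-quinone methide, 2-butanoyl-3-hydroxy-5-methoxy-4-methyl-6-methylidenecyclohexa-2,4-dien-1-one | CCCC(=O)C1=C(O)C(C)=C(OC)C(=C)C1=O | intermediate
21 | 2-acetyl-6-[(3-butanoyl-2,4-dihydroxy-6-methoxy-5-methylphenyl)methyl]-3,5-dihydroxy-4,4-dimethylcyclohexa-2,5-dien-1-one | CCCC(=O)c1c(O)c(C)c(OC)c(CC2=C(O)C(C)(C)C(O)=C(C(C)=O)C2=O)c1O | target

Total step count: 9. Longest linear sequence: 5 steps (1, 3, 4, 5, 9).

Steps most likely to fail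

Step 3. The ring of 4 is donor-stabilised and gem-dimethyl-substituted, so it needs a high temperature to open. At that temperature the vinylketene may be drained by a 1,5-hydrogen shift from a methyl group, and the terminal ynol ether may oligomerise before it captures the ketene.
- Fallback (sets out from 4 and 2, comes back at 12): the ketene is made with light instead of heat, and the ring expansion is run on an isolated four-membered ring.
- Compound 4 is irradiated (254 nm, quartz, Et2O, rt) in the presence of commercial 2, which does not lose ethylene at that temperature. This should give, via 8, the [2+2] adduct 3-ethoxy-4-(1-ethoxy-2-methylprop-1-en-1-yl)cyclobut-2-en-1-one F1, which is isolated.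
- A separate unimolecular thermolysis of this adduct in dilute toluene (about 140 °C) should pass through (3E)-3,5-diethoxy-6-methylhepta-1,3,5-trien-1-one F2. It should close to 3,5-diethoxy-6,6-dimethylcyclohexa-2,4-dien-1-one F3, which the acid hydrolysis of step 4 converts into 12.

Step 9. Three things may go wrong: exchange of the two halves by retro-Michael/Michael equilibration of the methylene bridge, self-capture of the quinone methide, or interception of the acetyl triketone by the liberated amine.
- Fallback (sets out from 14, uses 18, comes back at 21): electrophile and nucleophile swap roles.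
- Aminomethylation of 14 with formaldehyde and piperidine in EtOH should give 2-acetyl-3,5-dihydroxy-4,4-dimethyl-6-(piperidin-1-ylmethyl)cyclohexa-2,5-dien-1-one F4, isolated as its inner salt.
- On warming with 18 and NaOAc in dioxane it should lose piperidine to give the exocyclic enone 2-acetyl-3-hydroxy-4,4-dimethyl-6-methylidenecyclohex-2-ene-1,5-dione F5. The phenolate of 18 captures this enone through its only free ring carbon (Michael addition) to give 21.

Step 7. Site selectivity may be poor, with methylation of a chelated ortho hydroxyl, double methylation or C-methylation of the electron-rich ring.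
- Fallback (sets out from 17, comes back at 18): selectivity is moved from alkylation to dealkylation.
- Exhaustive O-methylation (excess Me2SO4, K2CO3, acetone, reflux) should give 1-(2,4,6-trimethoxy-3-methylphenyl)butan-1-one F6.
- BCl3 in CH2Cl2 then removes only the two methyl ethers ortho to the ketone by chelation-directed cleavage. The para methoxy group stays in place, and 18 results.

Further compounds
F1 | step 3 | 3-ethoxy-4-(1-ethoxy-2-methylprop-1-en-1-yl)cyclobut-2-en-1-one (racemic) | CCOC1=CC(=O)C1C(OCC)=C(C)C
F2 | step 3 | (3E)-3,5-diethoxy-6-methylhepta-1,3,5-trien-1-one | O=C=C/C(OCC)=C\C(OCC)=C(C)C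
F3 | step 3 | 3,5-diethoxy-6,6-dimethylcyclohexa-2,4-dien-1-one | CCOC1=CC(OCC)=CC(=O)C1(C)C
F4 | step 9 | 2-acetyl-3,5-dihydroxy-4,4-dimethyl-6-(piperidin-1-ylmethyl)cyclohexa-2,5-dien-1-one | CC(=O)C1=C(O)C(C)(C)C(O)=C(CN2CCCCC2)C1=O
F5 | step 9 | 2-acetyl-3-hydroxy-4,4-dimethyl-6-methylidenecyclohex-2-ene-1,5-dione | CC(=O)C1=C(O)C(C)(C)C(=O)C(=C)C1=O
F6 | step 7 | 1-(2,4,6-trimethoxy-3-methylphenyl)butan-1-one | CCCC(=O)c1c(OC)cc(OC)c(C)c1OC
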